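The veratroyl ester is disconnected at its aryl–carbonyl bond. The plan exploits the 1,3-relationship of the benzylic oxygen on C1 and the hydroxyl oxygen on C3 of the butane chain. Both oxygens are tied to the future ester carbonyl carbon, which becomes C2 of a 6-methylidene-1,3-dioxan-2-one, a cyclic enol carbonate made from a homopropargylic tert-butyl carbonate. Addition of 3,4-dimethoxyphenylmagnesium bromide to this ring forms the aryl–C(=O) bond and expels only the enolate oxygen. The ester therefore stays on the benzylic oxygen, and the C3 ketone is released as its self-protected magnesium enolate. A Prelog ketoreductase then sets C3 against the substrate bias.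

Key step: step 6

Assumption: the chain is numbered C1 (benzylic carbon bearing the ester oxygen) to C4 (terminal methyl), and a Prelog-type ketoreductase that accepts ketone 11 is taken from a commercial screening panel.

Step 1
Reactants: 1 (S)-but-3-yn-2-ol
Product: 2 (S)-but-3-yn-2-yl methanesulfonate
Conditions: MsCl, Et3N, CH2Cl2, −78 to 0 °C
Reagents that add atoms: methanesulfonyl chloride, CS(=O)(=O)Cl
Why: Sulfonylation of the alcohol oxygen (mesylate formation) does not touch the C–O bond, so the S configuration of 1 is retained.

Step 2
Reactants: 3 3-hydroxy-4,5-dimethoxybenzaldehyde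
Product: 4 3-(tert-butyldimethylsilyloxy)-4,5-dimethoxybenzaldehyde
Conditions: TBSCl, imidazole, DMF, rt
Reagents that add atoms: tert-butyldimethylsilyl chloride, CC(C)(C)[Si](C)(C)Cl
Why: Imidazole-promoted silyl ether formation masks the acidic phenol, which would otherwise quench diethylzinc and the Grignard reagent, as a group that survives all later steps and leaves with buffered fluoride.

Step 3
Reactants: 4 3-(tert-butyldimethylsilyloxy)-4,5-dimethoxybenzaldehyde; 2 (S)-but-3-yn-2-yl methanesulfonate
Product: 6 (1R,2R)-1-[3-(tert-butyldimethylsilyloxy)-4,5-dimethoxyphenyl]-2-methylbut-3-yn-1-ol, via allenylzinc 5 (not isolated)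
Conditions: Pd(OAc)2 (5 mol %), PPh3 (5 mol %), Et2Zn (3 equiv), THF, −20 °C; aq NH4Cl
Reagents that add atoms: none
Why: In this Marshall propargylation, anti SN2′ oxidative addition of Pd(0) to 2 and transmetalation give the axially chiral allenylzinc 5, which adds to 4 through a cyclic syn SE2′ transition state with the aryl group turned away from the allenyl methyl, so C2 is set as R by net inversion of the mesylate center and C1 as R by the anti preference, the minor syn isomer being removed by chromatography.

Step 4
Reactants: 6 (1R,2R)-1-[3-(tert-butyldimethylsilyloxy)-4,5-dimethoxyphenyl]-2-methylbut-3-yn-1-ol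
Product: 7 tert-butyl (1R,2R)-1-[3-(tert-butyldimethylsilyloxy)-4,5-dimethoxyphenyl]-2-methylbut-3-yn-1-yl carbonate
Conditions: Boc2O, DMAP (cat.), CH2Cl2, rt
Reagents that add atoms: di-tert-butyl dicarbonate, CC(C)(C)OC(=O)OC(=O)OC(C)(C)C
Why: DMAP-catalysed O-acylation with Boc anhydride (carbonate formation) places the future ester carbonyl carbon on the benzylic oxygen without touching either stereocenter.

Step 5
Reactants: 7 tert-butyl (1R,2R)-1-[3-(tert-butyldimethylsilyloxy)-4,5-dimethoxyphenyl]-2-methylbut-3-yn-1-yl carbonate
Product: 8 (4R,5S)-4-[3-(tert-butyldimethylsilyloxy)-4,5-dimethoxyphenyl]-5-methyl-6-methylidene-1,3-dioxan-2-one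
Conditions: (C6F5)3PAuCl/AgSbF6 (5 mol %), ClCH2CH2Cl, 0 °C to rt; filtration through neutral alumina
Reagents that add atoms: none
Why: In this gold(I)-catalysed 6-exo-dig cyclisation of a homopropargylic tert-butyl carbonate, the carbonyl oxygen attacks the internal carbon of the π-activated alkyne, isobutene is lost and protodeauration gives the exocyclic enol carbonate with ring atoms C4 and C5 untouched.

Step 6
Reactants: 8 (4R,5S)-4-[3-(tert-butyldimethylsilyloxy)-4,5-dimethoxyphenyl]-5-methyl-6-methylidene-1,3-dioxan-2-one; 9 3,4-dimethoxyphenylmagnesium bromide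
Product: 11 (1R,2S)-1-[3-(tert-butyldimethylsilyloxy)-4,5-dimethoxyphenyl]-2-methyl-3-oxobutyl 3,4-dimethoxybenzoate, via magnesium enolate 10 (not isolated)
Conditions: 9 (1.05 equiv, 0.5 M in THF, slow addition), THF, −78 °C; cannulated into AcOH/THF, −78 °C
Reagents that add atoms: none
Why: The aryl Grignard reagent adds to the ring carbonyl C2 and the tetrahedral magnesium alkoxide collapses by breaking the bond from C2 to the enol oxygen, which gives ester enolate 10, protonated at its terminal carbon on the cold acidic quench to methyl ketone 11. The closest known reaction types are the ester synthesis from Grignard reagents and activated carbonates or alkyl 1-imidazolecarboxylates, the release of regiodefined enolates from enol carbonates by organometallic reagents, and the aminolysis or alcoholysis of alkylidene cyclic carbonates to β-oxo carbamates and carbonates. No ring is closed and no stereocenter is created: the dioxanone ring is opened, and chain atoms C1 and C2 (ring atoms C4 and C5) are spectators because only the C3–C4 enolate forms and C2 is never deprotonated. The step needs regioselective ring opening, which is secured because an enolate oxygen (enol pKa near 11) is a far better leaving group than a benzylic alkoxide (pKa near 15), and the alternative pair of enol ester and alkoxide is also the less stable one, so the aroyl group ends only on the benzylic oxygen. It also needs mono-addition, which unlike with a dialkyl carbonate is secured because the ketone is born as its enolate and the product is a hindered, electron-rich benzoate far less electrophilic than the cyclic enol carbonate at −78 °C. Keeping the enolate cold and quenching it inversely should avoid proton exchange to the C2 enolate (β-elimination of the aroyloxy group) and intramolecular C-acylation.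

Step 7
Reactants: 11 (1R,2S)-1-[3-(tert-butyldimethylsilyloxy)-4,5-dimethoxyphenyl]-2-methyl-3-oxobutyl 3,4-dimethoxybenzoate
Product: 12 (1R,2R,3S)-1-[3-(tert-butyldimethylsilyloxy)-4,5-dimethoxyphenyl]-3-hydroxy-2-methylbutyl 3,4-dimethoxybenzoate
Conditions: Prelog-selective ketoreductase (NADPH-dependent alcohol dehydrogenase class), NADP+ (cat.), i-PrOH (10 vol %), DMSO (10 vol %), phosphate buffer pH 7.0, 30 °C
Reagents that add atoms: none
Why: In this enzymatic carbonyl reduction with NADPH recycled by isopropanol, a Prelog-type ketoreductase delivers hydride to the Re face of the methyl ketone and sets C3 as S under catalyst control at neutral pH, whereas Felkin–Anh control with small hydride reagents would favour the 3R epimer and basic reagents would trigger elimination or acyl migration.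

Step 8
Reactants: 12 (1R,2R,3S)-1-[3-(tert-butyldimethylsilyloxy)-4,5-dimethoxyphenyl]-3-hydroxy-2-methylbutyl 3,4-dimethoxybenzoate
Product: 13 (1R,2R,3S)-3-hydroxy-1-(3-hydroxy-4,5-dimethoxyphenyl)-2-methylbutyl 3,4-dimethoxybenzoate (CNP0124473.1)
Conditions: TBAF/AcOH (1:1.2), THF, 0 °C
Reagents that add atoms: none
Why: Fluoride-induced cleavage of the aryl silyl ether, buffered with acetic acid so that no alkoxide forms at C3, should free the phenol without 1,3-migration of the veratroyl group or change at any stereocenter.

Compound list
1 | (S)-but-3-yn-2-ol | C[C@H](O)C#C | starting material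
2 | (S)-but-3-yn-2-yl methanesulfonate | C[C@H](OS(C)(=O)=O)C#C | intermediate
3 | 3-hydroxy-4,5-dimethoxybenzaldehyde | O=Cc1cc(O)c(OC)c(OC)c1 | starting material
4 | 3-(tert-butyldimethylsilyloxy)-4,5-dimethoxybenzaldehyde | O=Cc1cc(O[Si](C)(C)C(C)(C)C)c(OC)c(OC)c1 | intermediate
5 | (Ra)-buta-1,2-dien-1-yl(ethyl)zinc, formed in the flask | CC([H])=[C@]=C([H])[Zn]CC | intermediate
6 | (1R,2R)-1-[3-(tert-butyldimethylsilyloxy)-4,5-dimethoxyphenyl]-2-methylbut-3-yn-1-ol | O[C@@H](c1cc(O[Si](C)(C)C(C)(C)C)c(OC)c(OC)c1)[C@H](C)C#C | intermediate
7 | tert-butyl (1R,2R)-1-[3-(tert-butyldimethylsilyloxy)-4,5-dimethoxyphenyl]-2-methylbut-3-yn-1-yl carbonate | CC(C)(C)OC(=O)O[C@@H](c1cc(O[Si](C)(C)C(C)(C)C)c(OC)c(OC)c1)[C@H](C)C#C | intermediate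
8 | (4R,5S)-4-[3-(tert-butyldimethylsilyloxy)-4,5-dimethoxyphenyl]-5-methyl-6-methylidene-1,3-dioxan-2-one | O=C1O[C@@H](c2cc(O[Si](C)(C)C(C)(C)C)c(OC)c(OC)c2)[C@H](C)C(=C)O1 | intermediate
9 | 3,4-dimethoxyphenylmagnesium bromide (commercial THF solution) | COc1ccc([Mg]Br)cc1OC | starting material
10 | terminal (C3=C4) bromomagnesium enolate of ketone 11, formed in the flask | COc1ccc(C(=O)O[C@@H](c2cc(O[Si](C)(C)C(C)(C)C)c(OC)c(OC)c2)[C@H](C)C(=C)O[Mg]Br)cc1OC | intermediate
11 | (1R,2S)-1-[3-(tert-butyldimethylsilyloxy)-4,5-dimethoxyphenyl]-2-methyl-3-oxobutyl 3,4-dimethoxybenzoate | COc1ccc(C(=O)O[C@@H](c2cc(O[Si](C)(C)C(C)(C)C)c(OC)c(OC)c2)[C@H](C)C(C)=O)cc1OC | intermediate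
12 | (1R,2R,3S)-1-[3-(tert-butyldimethylsilyloxy)-4,5-dimethoxyphenyl]-3-hydroxy-2-methylbutyl 3,4-dimethoxybenzoate | COc1ccc(C(=O)O[C@@H](c2cc(O[Si](C)(C)C(C)(C)C)c(OC)c(OC)c2)[C@H](C)[C@H](C)O)cc1OC | intermediate
13 | (1R,2R,3S)-3-hydroxy-1-(3-hydroxy-4,5-dimethoxyphenyl)-2-methylbutyl 3,4-dimethoxybenzoate | COc1ccc(C(=O)O[C@@H](c2cc(O)c(OC)c(OC)c2)[C@H](C)[C@H](C)O)cc1OC | target

Total step count: 8. Longest linear sequence: 7 steps (3 → 4 → 6 → 7 → 8 → 11 → 12 → 13).

Steps most likely to fail

**Step 6.**
- What may go wrong: a second addition of the Grignard reagent to the freshly formed ester. Alternatively, proton exchange may move the enolate to C2, followed by β-elimination of the aroyloxy group or C-acylation.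
- The fallback forms the same aryl–carbonyl bond by known chemistry. It sets out from alcohol 6 and comes back at ketone 11.
- Alcohol 6 is acylated with 1,1′-carbonyldiimidazole to the homopropargylic imidazole-1-carboxylate F1.
- F1 is treated with Grignard reagent 9 (ester synthesis from alkyl imidazolecarboxylates, with a second equivalent covering deprotonation of the alkyne) to give the homopropargylic 3,4-dimethoxybenzoate F2.
- Gold(I)-catalysed Markovnikov hydration of the terminal alkyne in wet dioxane, assisted by the ester carbonyl, then gives 11.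

**Step 5.**
- What may go wrong: competing attack of the electron-rich arene on the gold-activated alkyne (hydroarylation), or hydrolytic ring opening of the enol carbonate during isolation.
- The fallback replaces π-acid catalysis by halocyclisation and elimination. It sets out from carbonate 7 and comes back at enol carbonate 8.
- Lindlar semihydrogenation of 7 gives the homoallylic tert-butyl carbonate F3.
- Iodocarbonate cyclisation with IBr in toluene at −80 °C gives the all-equatorial iodomethyl carbonate F4.
- E2 elimination with DBU removes the C6 center again and gives 8.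

**Step 7.**
- What may go wrong: no enzyme of the panel may accept the bulky diaryl substrate. Slow turnover may also allow epimerisation at C2 or β-elimination in the buffer.
- The fallback replaces biocatalysis by small-molecule catalyst control. It sets out from ketone 11 and comes back at alcohol 12.
- It is a Corey–Bakshi–Shibata reduction with (R)-Me-CBS and catecholborane in toluene at −78 °C.
- The oxazaborolidine differentiates the methyl group from the branched chain, and the 3R epimer is removed by chromatography.
- This fallback makes no new compound (F0).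

Further compounds
F1 | step 6 | (1R,2R)-1-[3-(tert-butyldimethylsilyloxy)-4,5-dimethoxyphenyl]-2-methylbut-3-yn-1-yl 1H-imidazole-1-carboxylate | O=C(O[C@@H](c1cc(O[Si](C)(C)C(C)(C)C)c(OC)c(OC)c1)[C@H](C)C#C)n1ccnc1
F2 | step 6 | (1R,2R)-1-[3-(tert-butyldimethylsilyloxy)-4,5-dimethoxyphenyl]-2-methylbut-3-yn-1-yl 3,4-dimethoxybenzoate | COc1ccc(C(=O)O[C@@H](c2cc(O[Si](C)(C)C(C)(C)C)c(OC)c(OC)c2)[C@H](C)C#C)cc1OC
F3 | step 5 | tert-butyl (1R,2R)-1-[3-(tert-butyldimethylsilyloxy)-4,5-dimethoxyphenyl]-2-methylbut-3-en-1-yl carbonate | CC(C)(C)OC(=O)O[C@@H](c1cc(O[Si](C)(C)C(C)(C)C)c(OC)c(OC)c1)[C@H](C)C=C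
F4 | step 5 | (4R,5S,6S)-4-[3-(tert-butyldimethylsilyloxy)-4,5-dimethoxyphenyl]-6-(iodomethyl)-5-methyl-1,3-dioxan-2-one | O=C1O[C@@H](c2cc(O[Si](C)(C)C(C)(C)C)c(OC)c(OC)c2)[C@H](C)[C@@H](CI)O1
F0 | step 7 | none | none
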